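**Remarks on the chemistry.** Labdane numbering is used throughout: ring A = C1–C5/C10, ring B = C5–C10, C11–C12 on C9, C13=C14, C15 the ester carbon, C16 the CH2O carbon, C17 the carbon on C8, C20 the methyl on C10. The target has the ent-labdane configuration at C5, C9 and C10 (antipodal to sclareol-derived material), so the decalin is made by asymmetric cyclization. (3E,7E)-Homofarnesol is assumed to be purchasable as a fragrance-industry intermediate.

## Strategy

Everything rests on cutting the C12–C13 bond between the C11–C12 ethylene arm on C9 of ring B and the C13=C14–C15 enoate. The key step exploits that C13 is the β-carbon of this enoate: it is made electrophilic as the Z-enol triflate of a 4-(formyloxy)acetoacetate, while C12, also born electrophilic as a primary iodide released from the tetrahydrofuran of ent-ambrox, is polarity-reversed by zinc insertion. One stereoretentive Negishi coupling then joins the halves, fixes the 13E alkene (C12 cis to the ester) and brings in the C16 formate. Its precursor is a Δ7 trans-decalin with a plain C17 methyl; ring B is oxidised afterwards.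

Key step: step 7

## Route

Step 1
Reactants: 1 (3E,7E)-homofarnesol
Product: 2 (+)-ambrox (ent-ambrox)
Conditions: chiral IDPi Brønsted acid (antipode of the catalyst that forms (−)-ambrox, 2 mol%), (CF3)3COH, 25 °C
Reagents that add atoms: none
Why: Proton-initiated cationic polyene bicyclization with hydroxyl capture under confined chiral Brønsted-acid catalysis; chair–chair folding of the E,E-triene should set C5, C8, C9 and C10 as the trans-decalin with trans-fused tetrahydrofuran, and the antipodal catalyst should fix the absolute sense as the ent series.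

Step 2
Reactants: 2 (+)-ambrox
Product: 4 ent-13,14,15,16-tetranorlabd-8(17)-en-12-ol, via trimethylsilyl ether 3 (not isolated)
Conditions: TMSOTf, 2,6-di-tert-butyl-4-methylpyridine, CH2Cl2, −40 → 0 °C; then K2CO3, MeOH, rt
Reagents that add atoms: none
Why: Silyl-triflate-mediated eliminative (E1) cleavage of a tertiary alkyl ether: O-silylation, ionization of the tertiary C8–O bond and proton loss to the hindered pyridine should open the ring, and methanolysis frees the C12 alcohol; proton loss from C17 gives 4 and from C7 its Δ7 isomer 5, and the mixture is carried on because step 3 converges both to 5 (C5, C9, C10 untouched).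

Step 3
Reactants: 4 ent-13,14,15,16-tetranorlabd-8(17)-en-12-ol (crude, containing 5)
Product: 5 ent-13,14,15,16-tetranorlabd-7-en-12-ol
Conditions: Co(III)(salen)Cl [3,5-di-tert-butylsalicylidene/cyclohexanediamine ligand] (3 mol%), PhSiH3 (6 mol%), benzene, rt
Reagents that add atoms: none
Why: Metal-hydride hydrogen-atom-transfer (MHAT) alkene isomerization: reversible H-atom addition to the 1,1-disubstituted alkene gives the tertiary C8 radical, and H-atom loss from the accessible C7 methylene should give the trisubstituted Δ7 alkene, which no longer reacts, so the exo isomer is funnelled into 5 without touching C9.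

Step 4
Reactants: 5 ent-13,14,15,16-tetranorlabd-7-en-12-ol
Product: 6 ent-12-iodo-13,14,15,16-tetranorlabd-7-ene
Conditions: PPh3, imidazole, I2 (premixed), CH2Cl2, 0 °C → rt
Reagents that add atoms: iodine, II
Why: Appel-type iodination: the alkoxyphosphonium ion of the primary alcohol is displaced by iodide (SN2); premixing the reagents and the imidazole buffer should keep free iodine and acid away from the Δ7 alkene.

Step 5
Reactants: 7 methyl 4-chloroacetoacetate
Product: 8 methyl 4-(formyloxy)-3-oxobutanoate
Conditions: HCO2Na, Bu4NBr (cat.), DMF, rt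
Reagents that add atoms: sodium formate, [Na+].[O-]C=O
Why: SN2 displacement of the activated α-chloroketone by formate, which is too weakly basic to enolize the β-keto ester.

Step 6
Reactants: 8 methyl 4-(formyloxy)-3-oxobutanoate
Product: 9 methyl (2Z)-4-(formyloxy)-3-(trifluoromethylsulfonyloxy)but-2-enoate
Conditions: LiHMDS, THF, −78 °C; then Tf2O, −78 °C
Reagents that add atoms: triflic anhydride, O=S(=O)(OS(=O)(=O)C(F)(F)F)C(F)(F)F
Why: O-triflation of the lithium-chelated enolate of the β-keto ester; the chelate holds the enolate oxygen cis to the ester, so the Z-enol triflate should form, and −78 °C keeps the formate from being attacked.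

Step 7
Reactants: 6 ent-12-iodo-13,14,15,16-tetranorlabd-7-ene and 9 methyl (2Z)-4-(formyloxy)-3-(trifluoromethylsulfonyloxy)but-2-enoate
Product: 11 methyl ent-16-(formyloxy)labda-7,13E-dien-15-oate, via alkylzinc iodide 10 (not isolated)
Conditions: Zn dust (TMSCl/BrCH2CH2Br-activated), LiCl, THF, 40 °C; then 9 (1.1 equiv), PdCl2(dppf) (5 mol%), THF–NMP, 0 °C → rt
Reagents that add atoms: none
Why: Zinc inserts into the primary C12–I bond (polarity reversal of C12), Pd(0) adds oxidatively to the C13–O bond of the vinylogous acyl triflate 9, and transmetalation followed by reductive elimination forms the C12–C13 σ-bond. The closest known reaction type is the Negishi sp3–sp2 coupling of primary alkylzinc halides with Z-enol triflates or tosylates of β-keto esters, which proceeds with retention of alkene geometry. No ring is closed and no stereocentre is formed; the only stereochemical element created is the trisubstituted C13=C14 alkene, whose 13E geometry (C12 cis to the C15 ester, C16 trans) is dictated by the Z-triflate fixed in step 6. The step needs chemoselectivity for the enol triflate over the allylic C16 formate and over β-hydride elimination of the alkylpalladium: oxidative addition to the electron-poor enol triflate is fast at 0 °C, the wide-bite-angle dppf ligand speeds reductive elimination, and keeping 9 in slight excess means Pd(0) is never left alone with the allylic formate of 11. The alkylzinc iodide should not add to the methyl ester or the formate, and the isolated Δ7 alkene and the C5, C9 and C10 centres are spectators.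

Step 8
Reactants: 11 methyl ent-16-(formyloxy)labda-7,13E-dien-15-oate
Product: 12 methyl ent-16-(formyloxy)-17-oxolabda-7,13E-dien-15-oate
Conditions: SeO2 (1.2 equiv), pyridine (2 equiv), 1,4-dioxane, 80 °C
Reagents that add atoms: selenium dioxide, O=[Se]=O
Why: Riley allylic oxidation (ene reaction then [2,3]-shift) of the electron-rich ring alkene at the C17 methyl on its more substituted carbon, carried through to the enal; the electron-poor C13=C14 enoate is far less reactive in the ene step, and limiting the oxidant should avoid later hydroxylation at C9.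

Step 9
Reactants: 12 methyl ent-16-(formyloxy)-17-oxolabda-7,13E-dien-15-oate
Product: 13 methyl ent-17-(tert-butyldimethylsilyloxy)-16-(formyloxy)labda-6,8(17),13E-trien-15-oate
Conditions: TBSOTf, Et3N, CH2Cl2, 0 °C
Reagents that add atoms: tert-butyldimethylsilyl triflate, CC(C)(C)[Si](C)(C)OS(=O)(=O)C(F)(F)F
Why: Soft enolization of the enal: O-silylation and γ-deprotonation at C6 (the only position that gives a conjugated dienolate; H-9 is not acidified) should give the 1-silyloxydiene, while the ester and formate are not enolized by Et3N.

Step 10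
Reactants: 13 methyl ent-17-(tert-butyldimethylsilyloxy)-16-(formyloxy)labda-6,8(17),13E-trien-15-oate
Product: 15 methyl (2E)-4-(formyloxy)-3-{2-[(1S,4R,4aR,8aS)-2-formyl-4-hydroxy-5,5,8a-trimethyl-1,4,4a,5,6,7,8,8a-octahydronaphthalen-1-yl]ethyl}but-2-enoate (target), via silyloxy epoxide 14 (not isolated)
Conditions: dimethyldioxirane, acetone–CH2Cl2, −78 → −30 °C; then HF·pyridine, THF, 0 °C
Reagents that add atoms: dimethyldioxirane, CC1(C)OO1
Why: Vinylogous Rubottom oxidation: the terminal C6=C7 bond of the dienol ether is epoxidized (the known γ-mode for linear dienol ethers; C8 is fully substituted), and vinylogous opening with loss of silicon returns the enal with oxygen on C6; the oxidant should approach the face opposite the C10 methyl and the axial C4 methyl, both of which sit 1,3-diaxial over the other face, so the C6 hydroxyl ends trans to C20 and cis to H-5.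

## Compound list

1 | (3E,7E)-homofarnesol [(3E,7E)-4,8,12-trimethyltrideca-3,7,11-trien-1-ol] | CC(C)=CCC/C(C)=C/CC/C(C)=C/CCO | starting material
2 | (+)-ambrox, ent-ambrox [(3aS,5aR,9aR,9bS)-3a,6,6,9a-tetramethyldodecahydronaphtho[2,1-b]furan] | C[C@@]12CCCC([C@H]1CC[C@]3([C@H]2CCO3)C)(C)C | intermediate
3 | O-trimethylsilyl ether of 4 | C[Si](C)(C)OCC[C@@H]1C(=C)CC[C@@H]2C(C)(C)CCC[C@@]12C | intermediate (not isolated)
4 | ent-13,14,15,16-tetranorlabd-8(17)-en-12-ol (exo-methylene alcohol; H-5 and H-9 on the face opposite C20) | OCC[C@@H]1C(=C)CC[C@@H]2C(C)(C)CCC[C@@]12C | intermediate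
5 | ent-13,14,15,16-tetranorlabd-7-en-12-ol | OCC[C@@H]1C(C)=CC[C@@H]2C(C)(C)CCC[C@@]12C | intermediate
6 | ent-12-iodo-13,14,15,16-tetranorlabd-7-ene | ICC[C@@H]1C(C)=CC[C@@H]2C(C)(C)CCC[C@@]12C | intermediate
7 | methyl 4-chloroacetoacetate | COC(=O)CC(=O)CCl | starting material
8 | methyl 4-(formyloxy)-3-oxobutanoate | COC(=O)CC(=O)COC=O | intermediate
9 | methyl (2Z)-4-(formyloxy)-3-(trifluoromethylsulfonyloxy)but-2-enoate (triflate cis to the ester) | COC(=O)/C=C(\OS(=O)(=O)C(F)(F)F)COC=O | intermediate
10 | alkylzinc iodide from 6 (zinc on C12) | I[Zn]CC[C@@H]1C(C)=CC[C@@H]2C(C)(C)CCC[C@@]12C | intermediate (not isolated)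
11 | methyl ent-16-(formyloxy)labda-7,13E-dien-15-oate | COC(=O)/C=C(\CC[C@@H]1C(C)=CC[C@@H]2C(C)(C)CCC[C@@]12C)COC=O | intermediate
12 | methyl ent-16-(formyloxy)-17-oxolabda-7,13E-dien-15-oate | COC(=O)/C=C(\CC[C@@H]1C(C=O)=CC[C@@H]2C(C)(C)CCC[C@@]12C)COC=O | intermediate
13 | methyl ent-17-(tert-butyldimethylsilyloxy)-16-(formyloxy)labda-6,8(17),13E-trien-15-oate (enol ether geometry not controlled) | COC(=O)/C=C(\CC[C@@H]1C(=CO[Si](C)(C)C(C)(C)C)C=C[C@@H]2C(C)(C)CCC[C@@]12C)COC=O | intermediate
14 | 6,7-epoxide of 13 (epoxide oxygen trans to the C10 methyl) | COC(=O)/C=C(\CC[C@@H]1C(=CO[Si](C)(C)C(C)(C)C)[C@H]3O[C@H]3[C@@H]2C(C)(C)CCC[C@@]12C)COC=O | intermediate (not isolated)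
15 | methyl (2E)-4-(formyloxy)-3-{2-[(1S,4R,4aR,8aS)-2-formyl-4-hydroxy-5,5,8a-trimethyl-1,4,4a,5,6,7,8,8a-octahydronaphthalen-1-yl]ethyl}but-2-enoate | COC(=O)/C=C(\CC[C@@H]1C(C=O)=C[C@@H](O)[C@@H]2C(C)(C)CCC[C@@]12C)COC=O | target

## Step count and risks

Total step count: 10. Longest linear sequence: 8 steps (steps 1, 2, 3, 4, 7, 8, 9, 10).

The three steps most likely to fail:

**Step 2.** The silylated ether may ionize sluggishly or re-close. Proton loss from C9 would erase the C9 stereocentre, and the C8 cation may undergo hydride or methyl shifts before elimination. The fallback sets out from 2 and comes back at 4, using only known steps. Oxidation of the ether α-methylene with catalytic RuCl3/NaIO4 should give ent-sclareolide F1. LiAlH4 should reduce it to ent-13,14,15,16-tetranorlabdane-8,12-diol F2 (8-hydroxyl on the same face as H-9). Acetic anhydride/pyridine should acetylate only the primary hydroxyl, giving the 12-acetate F3. SOCl2/pyridine at −78 °C should dehydrate the equatorial tertiary alcohol into the C17 methyl group, since no ring hydrogen is anti-periplanar, giving the exo-methylene acetate F4. K2CO3/MeOH then gives 4, which enters step 3.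

**Step 7.** Pd(0) may ionize the allylic formate of 9 or 11, leading to reduction or allyl transfer; the formyl group may be lost; the alkylpalladium may undergo β-hydride elimination; or the alkene geometry may leak through the β-acylvinyl palladium. The fallback sets out from 6 and comes back at 11, changing both the organometallic partner and the point at which the formate is introduced. Methyl 4-(tert-butyldimethylsilyloxy)-3-oxobutanoate F5 is made by crossed Claisen condensation of commercial methyl (tert-butyldimethylsilyloxy)acetate with the lithium enolate of methyl acetate, and is converted as in step 6 into its Z-enol triflate F6. Iodide 6 is lithiated with t-BuLi at −78 °C and trapped with B-methoxy-9-BBN to give the lithium borinate F7. B-alkyl Suzuki–Miyaura coupling of F7 with F6 (PdCl2(dppf), K3PO4, DMF, rt) should give methyl ent-16-(tert-butyldimethylsilyloxy)labda-7,13E-dien-15-oate F8. Bu4NF/AcOH should free methyl ent-16-hydroxylabda-7,13E-dien-15-oate F9, which cannot lactonize because the ester is trans to C16. Formic acetic anhydride/pyridine should then formylate it to 11.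

**Step 10.** Oxidation may occur at the enol-ether double bond (α-attack at C8) instead of C6=C7, the oxidant may approach from the hindered face, or the dienol ether may hydrolyse back to 12 before it is oxidised. The fallback sets out from 13 and comes back at 15. Sensitised photooxygenation (O2, tetraphenylporphyrin, hν, CH2Cl2–MeOH, −40 °C) should deliver oxygen to C6 from the same open face and, after loss of silicon to methanol, give methyl ent-16-(formyloxy)-6-hydroperoxy-17-oxolabda-7,13E-dien-15-oate F10. PPh3 should reduce the hydroperoxide to 15.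

## Further compounds

F1 | step 2 | ent-sclareolide | C[C@@]12CCCC([C@H]1CC[C@]3([C@H]2CC(=O)O3)C)(C)C
F2 | step 2 | ent-13,14,15,16-tetranorlabdane-8,12-diol | OCC[C@@H]1[C@@](C)(O)CC[C@@H]2C(C)(C)CCC[C@@]12C
F3 | step 2 | ent-12-acetoxy-13,14,15,16-tetranorlabdan-8-ol | CC(=O)OCC[C@@H]1[C@@](C)(O)CC[C@@H]2C(C)(C)CCC[C@@]12C
F4 | step 2 | ent-12-acetoxy-13,14,15,16-tetranorlabd-8(17)-ene | CC(=O)OCC[C@@H]1C(=C)CC[C@@H]2C(C)(C)CCC[C@@]12C
F5 | step 7 | methyl 4-(tert-butyldimethylsilyloxy)-3-oxobutanoate | COC(=O)CC(=O)CO[Si](C)(C)C(C)(C)C
F6 | step 7 | methyl (2Z)-4-(tert-butyldimethylsilyloxy)-3-(trifluoromethylsulfonyloxy)but-2-enoate | COC(=O)/C=C(\OS(=O)(=O)C(F)(F)F)CO[Si](C)(C)C(C)(C)C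
F7 | step 7 | lithium B-methoxy-B-(ent-13,14,15,16-tetranorlabd-7-en-12-yl)-9-borabicyclo[3.3.1]nonanuide | [Li+].CO[B-]4(CC[C@@H]1C(C)=CC[C@@H]2C(C)(C)CCC[C@@]12C)C5CCCC4CCC5
F8 | step 7 | methyl ent-16-(tert-butyldimethylsilyloxy)labda-7,13E-dien-15-oate | COC(=O)/C=C(\CC[C@@H]1C(C)=CC[C@@H]2C(C)(C)CCC[C@@]12C)CO[Si](C)(C)C(C)(C)C
F9 | step 7 | methyl ent-16-hydroxylabda-7,13E-dien-15-oate | COC(=O)/C=C(\CC[C@@H]1C(C)=CC[C@@H]2C(C)(C)CCC[C@@]12C)CO
F10 | step 10 | methyl ent-16-(formyloxy)-6-hydroperoxy-17-oxolabda-7,13E-dien-15-oate (hydroperoxide trans to C20) | COC(=O)/C=C(\CC[C@@H]1C(C=O)=C[C@@H](OO)[C@@H]2C(C)(C)CCC[C@@]12C)COC=O
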